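The C5–C5' axis is cut to two identical hydroxyquinones. In each ring (C1 carbonyl, C2 OH, C3 CH3, C4 carbonyl, C5 axis carbon, C6 arylethyl carbon) the meta-related oxygens at C2 and C4 around C3 mark an oxidised 2-methyl-5-(arylethyl)resorcinol, the folding pattern of a tetraketide. The route rests on closing that ring from an open chain. In methyl 9-(2-methoxyphenyl)-4-methyl-3,5,7-trioxononanoate the C2 methylene adds to the C7 ketone. Loss of water and tautomerisation then give the fully substituted resorcylate in one operation, because the methyl group, both oxygens and the arylethyl arm already sit in the chain. Ester hydrolysis with decarboxylation, Teuber oxidation and quinone–hydroquinone coupling at the only free ring carbon complete the target.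

Key step: step 4

Assumption: the target string bears no axial descriptor, so the C5–C5' axis, which has four ortho substituents, is made as the racemate.

Remarks on structure and design (chain numbering: C1 = carboxyl carbon, C9 = ArCH2):
- **Mode of closure.** The reacting enolate bond C2=C3 lies inside the ring being formed. The closure is therefore 6-(enolendo)-exo-trig, and only the minor ester-enolate canonical form would count as enolexo.
- **Mapping.** The decarboxylated resorcinol has a mirror plane through its methyl-bearing and arylethyl-bearing carbons, so its two ring CH positions are equivalent. Chain C2 thus ends as C5 in some quinone rings and as C1 in others, and the bond made in the key step is accordingly C5–C6 or C1–C6.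
- **Precursor.** A free 3,5,7-triketo acid is a β-keto acid that loses CO2 and lactonises on handling. It is therefore carried as its methyl ester, which keeps C2 doubly activated. The price is one more competitor, the C6-to-C1 Claisen closure to an acylphloroglucinol, which the conditions of step 4 must also suppress.
- **Assembly.** The chain is grown from the ester end. The last deprotonation then has only the C6 methyl to choose, and no methyl-versus-methylene ambiguity arises.

Step 1
Reactants: 1 methyl 3-oxopentanoate; 2 N-methoxy-N-methylacetamide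
Product: 3 methyl 4-methyl-3,5-dioxohexanoate (keto–enol mixture)
Conditions: LiN(iPr)2 (LDA, 2.2 equiv), THF, 0 °C; then 2, −78 → 0 °C; cold 1 M HCl
Reagents that add atoms: none
Why: γ-Acylation of a β-keto ester dianion (Weinreb ketone synthesis): the dianion reacts at its more basic γ-carbon, the chelated tetrahedral adduct holds until the quench so that neither double addition nor proton transfer from the more acidic product interferes, and the new C4 centre is an epimerisable β-dicarbonyl CH that later becomes sp2 and needs no control.

Step 2
Reactants: 4 3-(2-methoxyphenyl)propanoic acid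
Product: 6 N-methoxy-3-(2-methoxyphenyl)-N-methylpropanamide, via acyl imidazole 5 (not isolated)
Conditions: CDI (1.1 equiv), CH2Cl2, rt; then MeNHOMe·HCl (1.2 equiv), rt
Reagents that add atoms: N,O-dimethylhydroxylamine hydrochloride, CNOC.Cl; 1,1'-carbonyldiimidazole, O=C(n1ccnc1)n1ccnc1 (imidazolyl group of 5 only)
Why: Amide formation through an acyl imidazole: CDI activates the acid with loss of CO2 and the hydroxylamine then displaces imidazole, under conditions that leave the aryl methyl ether untouched.

Step 3
Reactants: 3 methyl 4-methyl-3,5-dioxohexanoate; 6 N-methoxy-3-(2-methoxyphenyl)-N-methylpropanamide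
Product: 7 methyl 9-(2-methoxyphenyl)-4-methyl-3,5,7-trioxononanoate (tautomer mixture, used crude)
Conditions: 3, LiN(iPr)2 (LDA, 3.3 equiv), THF, −78 → 0 °C; 6, −78 → −10 °C; cold 1 M HCl to pH 4–5
Reagents that add atoms: none
Why: Terminal acylation of a 3,5-dioxo ester trianion (polyanion chemistry combined with the Weinreb ketone synthesis): once C2 and C4 are ionised the C6 methyl is the only site left for the third deprotonation, this last-formed carbanion is the most nucleophilic one, and the stable tetrahedral adduct releases the acidic C6 methylene of 7 only on quenching.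

Step 4
Reactants: 7 methyl 9-(2-methoxyphenyl)-4-methyl-3,5,7-trioxononanoate
Product: 9 methyl 2,4-dihydroxy-6-[2-(2-methoxyphenyl)ethyl]-3-methylbenzoate, via cyclic aldol 8 (not isolated)
Conditions: Cs2CO3 (2 equiv), MeOH, 0 °C → rt; then HCl in MeOH to pH 2, rt
Reagents that add atoms: none
Why: Carbonate ionises the doubly activated positions of the chain, the C2 enolate (held between the ester and the C3 ketone) adds to the C7 carbonyl to give cyclic aldol 8, and acidification completes the loss of water, after which tautomerisation of the C3 and C5 carbonyls to phenols makes the sequence irreversible. The closest known reaction type is the biomimetic aldol aromatisation of 3,5,7-triketo esters to resorcylates, including members that carry a carbon substituent at C4. The single ring (chain C2 to C7) closes in the 6-(enolendo)-exo-trig mode, since the reacting C2=C3 enolate bond lies inside the new ring and the C7=O bond outside it. No stereocentre is set: C4 of 7 is epimerisable and the sp3 centres of 8 disappear on aromatisation. Selectivity is needed against the C8-to-C3 aldol, the C6-to-C1 Claisen closure to an acylphloroglucinol, lactonisation of the C5 enol onto C1 to a 4-hydroxy-2-pyrone and acid-induced closure to a 4-pyranone. The substrate secures it because C8 is flanked by one carbonyl only and is not ionised by carbonate, a ketone accepts a stabilised enolate faster than an ester does, methanol returns any acyl exchange at C1 to the same methyl ester, and acid is admitted only after ring closure.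

Step 5
Reactants: 9 methyl 2,4-dihydroxy-6-[2-(2-methoxyphenyl)ethyl]-3-methylbenzoate
Product: 11 5-[2-(2-methoxyphenyl)ethyl]-2-methylbenzene-1,3-diol, via resorcylic acid 10 (not isolated)
Conditions: KOH (6 equiv), MeOH–H2O, reflux, Ar; then 3 M HCl to pH 1, 90 °C
Reagents that add atoms: potassium hydroxide, [K+].[OH-] (its oxygen enters 10 only and leaves again as CO2)
Why: Saponification followed by protodecarboxylation: ipso protonation of 10 is assisted by hydroxyl groups ortho and para to the carboxyl-bearing carbon, as in orsellinic-type acids, while the aryl methyl ether is inert to aqueous alkali and dilute acid.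

Step 6
Reactants: 11 5-[2-(2-methoxyphenyl)ethyl]-2-methylbenzene-1,3-diol
Product: 12 2-hydroxy-6-[2-(2-methoxyphenyl)ethyl]-3-methylcyclohexa-2,5-diene-1,4-dione (C5–H monomer in the ring numbering of the overview)
Conditions: (KSO3)2NO (2.5 equiv), KH2PO4 buffer (pH about 6), H2O–acetone, 0 °C → rt
Reagents that add atoms: potassium nitrosodisulfonate (KSO3)2NO, [K+].[K+].[O]N(S(=O)(=O)[O-])S(=O)(=O)[O-] (one oxygen atom)
Why: Teuber oxidation: one nitroxyl radical removes a phenolic hydrogen and a second delivers oxygen to the free carbon para to that hydroxyl, and because the two candidate carbons are equivalent by symmetry, the position between the hydroxyls is blocked by methyl and the anisole ring has no phenolic OH, a single hydroxy-p-quinone should result.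

Step 7
Reactants: 12 2-hydroxy-6-[2-(2-methoxyphenyl)ethyl]-3-methylcyclohexa-2,5-diene-1,4-dione (two equivalents)
Product: 15 4,4'-dihydroxy-2,2'-bis[2-(2-methoxyphenyl)ethyl]-5,5'-dimethyl[1,1'-bi(cyclohexa-1,4-dien-1-yl)]-3,3',6,6'-tetrone (the target; racemic about the axis), via benzenetriol 13 (not isolated), via biphenylhexol 14 (not isolated)
Conditions: (a) one half of 12, aq. Na2S2O4, EtOAc, rt, Ar, organic phase dried and concentrated; (b) other half of 12, degassed AcOH, MeSO3H (10 mol %), 40 °C; (c) aq. FeCl3 (4 equiv per dimer), slow addition, rt; dilute HCl work-up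
Reagents that add atoms: none
Why: Quinone–hydroquinone coupling (acid-promoted conjugate arylation, the reaction type by which 1,2,4-benzenetriol and methoxybenzoquinone dimerise): triol 13 is nucleophilic and protonated 12 electrophilic at the same and only unsubstituted ring carbon C5, so only the C5–C5' biaryl 14 can form, it has no free ring position for oligomerisation, slowly added FeCl3 recycles leftover 13 into 12 and dehydrogenates 14 to the bis-quinone, the singly activated anisole rings stay spectators, and the axis forms as the racemate.

Compound list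
1 | methyl 3-oxopentanoate | CCC(=O)CC(=O)OC | starting material
2 | N-methoxy-N-methylacetamide | CC(=O)N(C)OC | starting material
3 | methyl 4-methyl-3,5-dioxohexanoate | COC(=O)CC(=O)C(C)C(C)=O | intermediate
4 | 3-(2-methoxyphenyl)propanoic acid | COc1ccccc1CCC(=O)O | starting material
5 | 1-(imidazol-1-yl)-3-(2-methoxyphenyl)propan-1-one | COc1ccccc1CCC(=O)n1ccnc1 | intermediate
6 | N-methoxy-3-(2-methoxyphenyl)-N-methylpropanamide | COc1ccccc1CCC(=O)N(C)OC | intermediate
7 | methyl 9-(2-methoxyphenyl)-4-methyl-3,5,7-trioxononanoate (C4 epimerisable) | COC(=O)CC(=O)C(C)C(=O)CC(=O)CCc1ccccc1OC | intermediate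
8 | methyl 2-hydroxy-2-[2-(2-methoxyphenyl)ethyl]-5-methyl-4,6-dioxocyclohexane-1-carboxylate (transient diastereomer and tautomer mixture) | COC(=O)C1C(=O)C(C)C(=O)CC1(O)CCc1ccccc1OC | intermediate
9 | methyl 2,4-dihydroxy-6-[2-(2-methoxyphenyl)ethyl]-3-methylbenzoate | COC(=O)c1c(O)c(C)c(O)cc1CCc1ccccc1OC | intermediate
10 | 2,4-dihydroxy-6-[2-(2-methoxyphenyl)ethyl]-3-methylbenzoic acid | OC(=O)c1c(O)c(C)c(O)cc1CCc1ccccc1OC | intermediate
11 | 5-[2-(2-methoxyphenyl)ethyl]-2-methylbenzene-1,3-diol | COc1ccccc1CCc1cc(O)c(C)c(O)c1 | intermediate
12 | 2-hydroxy-6-[2-(2-methoxyphenyl)ethyl]-3-methylcyclohexa-2,5-diene-1,4-dione | COc1ccccc1CCC1=CC(=O)C(C)=C(O)C1=O | intermediate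
13 | 6-[2-(2-methoxyphenyl)ethyl]-3-methylbenzene-1,2,4-triol | COc1ccccc1CCc1cc(O)c(C)c(O)c1O | intermediate
14 | 6,6'-bis[2-(2-methoxyphenyl)ethyl]-3,3'-dimethyl[1,1'-biphenyl]-2,2',4,4',5,5'-hexol | COc1ccccc1CCc1c(O)c(O)c(C)c(O)c1-c1c(CCc2ccccc2OC)c(O)c(O)c(C)c1O | intermediate
15 | 4,4'-dihydroxy-2,2'-bis[2-(2-methoxyphenyl)ethyl]-5,5'-dimethyl[1,1'-bi(cyclohexa-1,4-dien-1-yl)]-3,3',6,6'-tetrone | COc1ccccc1CCC1=C(C2=C(CCc3ccccc3OC)C(=O)C(O)=C(C)C2=O)C(=O)C(C)=C(O)C1=O | target

Total steps: 7. Longest linear sequence: 6 steps (1 → 3 → 7 → 9 → 11 → 12 → 15; the branch from 4 is equally long).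

Steps most likely to fail

**Step 4.** The open chain may be diverted before the aldol closes. The possible diversions are O-acylation of the C5 enol by the ester, Claisen closure from C6, and retro-Claisen cleavage by methoxide at the methyl-bearing C4.

The fallback sets out from 6 and returns at 9. It builds the ring at the cyclohexanedione level and dehydrogenates it afterwards. Amide 6 is reduced with iBu2AlH (THF, −78 °C) to 3-(2-methoxyphenyl)propanal F1. Horner–Wadsworth–Emmons olefination with diethyl (2-oxobutyl)phosphonate (LiCl, iPr2NEt, MeCN) gives (E)-7-(2-methoxyphenyl)hept-4-en-3-one F2. Dimethyl malonate and NaOMe in refluxing MeOH add in Michael fashion to give dimethyl 2-[1-(2-methoxyphenyl)-5-oxoheptan-3-yl]propanedioate F3. In the same flask F3 closes by Dieckmann-type condensation from the CH2 of the ethyl ketone to methyl 6-[2-(2-methoxyphenyl)ethyl]-3-methyl-2,4-dioxocyclohexane-1-carboxylate F4. Dehydrogenation with DDQ (dioxane, reflux) then gives 9.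

**Step 7.** Bond formation at the doubly flanked C5 may be so slow that redox exchange merely interconverts quinone and triol. Coupling through oxygen instead of carbon may also intervene.

The fallback sets out from 12 and returns at 15. It replaces the oxidative coupling by a reductive coupling of an aryl halide.
- Reductive methylation of 12 (Na2S2O4, then Me2SO4, K2CO3, acetone, reflux, passing through 13) gives 2,3,5-trimethoxy-1-[2-(2-methoxyphenyl)ethyl]-4-methylbenzene F5.
- N-Iodosuccinimide with catalytic CF3CO2H in MeCN iodinates the only free position of the far more electron-rich ring to give 1-iodo-2,4,5-trimethoxy-6-[2-(2-methoxyphenyl)ethyl]-3-methylbenzene F6.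
- Ullmann homocoupling (activated Cu powder, DMF, 150 °C) gives 2,2',4,4',5,5'-hexamethoxy-6,6'-bis[2-(2-methoxyphenyl)ethyl]-3,3'-dimethyl-1,1'-biphenyl F7.
- Oxidative demethylation with (NH4)2Ce(NO3)6 in MeCN–H2O gives 4,4'-dimethoxy-2,2'-bis[2-(2-methoxyphenyl)ethyl]-5,5'-dimethyl[1,1'-bi(cyclohexa-1,4-dien-1-yl)]-3,3',6,6'-tetrone F8.
- Addition–elimination hydrolysis of the two vinylogous esters (aq. NaOH, MeOH, rt, then HCl) gives 15.

**Step 3.** The third deprotonation may stay incomplete, the terminal carbanion may take a proton from the α-CH2 of the amide instead of adding, or the chain may cyclise in an uncontrolled way on quenching.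

The fallback sets out from 6 and returns at 10. It reverses the order of the two polyanion events. The amide then meets only a dianion, and the trianion meets CO2, which can neither be enolised nor donate a proton. Commercial 3-methylpentane-2,4-dione is converted with LiN(iPr)2 (2.2 equiv) into its dianion and acylated at a terminal methyl by 6, giving 8-(2-methoxyphenyl)-3-methyloctane-2,4,6-trione F9. Three equivalents of LiN(iPr)2 ionise C3, C5 and, kinetically, the C1 methyl rather than the C7 methylene. CO2 then gives 9-(2-methoxyphenyl)-4-methyl-3,5,7-trioxononanoic acid F10, which is kept cold. In aqueous acetate buffer (pH about 5) F10 closes by the same C2-to-C7 aldol to 10, which is heated as in step 5 to give 11.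

Further compounds
F1 | step 4 | 3-(2-methoxyphenyl)propanal | O=CCCc1ccccc1OC
F2 | step 4 | (E)-7-(2-methoxyphenyl)hept-4-en-3-one | CCC(=O)/C=C/CCc1ccccc1OC
F3 | step 4 | dimethyl 2-[1-(2-methoxyphenyl)-5-oxoheptan-3-yl]propanedioate (racemic) | CCC(=O)CC(CCc1ccccc1OC)C(C(=O)OC)C(=O)OC
F4 | step 4 | methyl 6-[2-(2-methoxyphenyl)ethyl]-3-methyl-2,4-dioxocyclohexane-1-carboxylate (diastereomer and tautomer mixture) | COC(=O)C1C(CCc2ccccc2OC)CC(=O)C(C)C1=O
F5 | step 7 | 2,3,5-trimethoxy-1-[2-(2-methoxyphenyl)ethyl]-4-methylbenzene | COc1ccccc1CCc1cc(OC)c(C)c(OC)c1OC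
F6 | step 7 | 1-iodo-2,4,5-trimethoxy-6-[2-(2-methoxyphenyl)ethyl]-3-methylbenzene | COc1ccccc1CCc1c(I)c(OC)c(C)c(OC)c1OC
F7 | step 7 | 2,2',4,4',5,5'-hexamethoxy-6,6'-bis[2-(2-methoxyphenyl)ethyl]-3,3'-dimethyl-1,1'-biphenyl | COc1ccccc1CCc1c(OC)c(OC)c(C)c(OC)c1-c1c(CCc2ccccc2OC)c(OC)c(OC)c(C)c1OC
F8 | step 7 | 4,4'-dimethoxy-2,2'-bis[2-(2-methoxyphenyl)ethyl]-5,5'-dimethyl[1,1'-bi(cyclohexa-1,4-dien-1-yl)]-3,3',6,6'-tetrone | COc1ccccc1CCC1=C(C2=C(CCc3ccccc3OC)C(=O)C(OC)=C(C)C2=O)C(=O)C(C)=C(OC)C1=O
F9 | step 3 | 8-(2-methoxyphenyl)-3-methyloctane-2,4,6-trione | CC(=O)C(C)C(=O)CC(=O)CCc1ccccc1OC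
F10 | step 3 | 9-(2-methoxyphenyl)-4-methyl-3,5,7-trioxononanoic acid | OC(=O)CC(=O)C(C)C(=O)CC(=O)CCc1ccccc1OC
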